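Caryophyllane locants are used for the carbocycle throughout: C1/C9 are the cyclobutane–nine-ring fusion, C10 is CH2, C11 is CMe2, C4 carries the methyl group C12 and the ring oxygen, C8 carries the exocyclic methylene, and C1′ is the benzylic carbon. In the names of the bicyclic intermediates chroman locants are used (chroman C2 = C4, C3 = C5, C4 = C1′).

## Analysis of the target

Target 26 is a tetracycle. A fully substituted phloroglucinol ring (ring A, two free OH and two CHO) is part of a chroman (ring B). Ring B is trans-fused across C4–C5 to a nine-membered carbocycle (ring C, C1–C9), which is trans-fused across C1–C9 to a cyclobutane (ring D: C1, C9, C10, C11) with a gem-dimethyl group on C11. C8 bears an exocyclic methylene and C1′ a phenyl group.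

There are five stereocentres, 1R,4R,5S,9S,1′R. H-1′ and H-5 are trans. The C4 methyl group is trans to H-5, so C3 and C6 leave ring B as two equatorial, gauche arms. C4 is a fully substituted ether carbon. H-1 and H-9 are trans, with H-1 on the side of H-5. The triad C1′/C5/C4 is contiguous, but C1 and C9 are two and three methylene groups away from it, so their configuration must be relayed across a medium ring.

The sensitive elements are the two o-hydroxyaryl aldehydes (not compatible with ylides, organometallics or hydrides), the electron-rich arene, the acid-labile 1,1-disubstituted alkene, the tertiary alkyl aryl ether, and C9, which can be epimerised only while C8 is a carbonyl carbon. The hard parts are the closure of a nine-membered ring, the strained trans-fused cyclobutane with a quaternary carbon, and the configuration of C1 relative to the chroman.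

The strategy rests on ring D. Its bonds C1–C9 and C10–C11 are the two bonds a formal [2+2] would make between a terminal alkyne C9≡C10 on the C5 arm and a prenyl-type alkene C1=C11 on the C4 arm. Making them closes ring C and ring D together from an open-chain chroman.

## Retrosynthetic reasoning

**26 ⇒ 24.** The two aryl–CHO bonds are cut first. The aldehydes would not survive the olefination, organometallic and hydride steps, and diphenol 24 is the most nucleophilic arene of the sequence. The forward reaction is a double Vilsmeier–Haack formylation that must leave the exocyclic alkene alone.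

**24 ⇒ 23 ⇒ 22.** The C8=C13 bond is cut to ketone 23 (Wittig methylenation). The two O-methyl groups are removed one step earlier, on ketone 22. Lewis-acid ether cleavage is safe on a ketone but not on a 1,1-disubstituted alkene, and nucleophilic demethylation after methylenation would stall once the first phenoxide has formed.

**22 ⇒ 21 ⇒ 20.** The C9–H configuration is traced to the cis-fused ketone 21 (epimerisation through the C8 enolate) and the two C–H bonds at C9 and C10 to enone 20 (hydrogenation). The C8 carbonyl thus serves as the precursor of the methylene group, the activator of the cyclobutene and the handle that lets C9 settle in the thermodynamic trans fusion.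

**20 ⇒ 19 ⇒ 18.** Enone 20 comes from the cyclobutenyl silyl ether 18 by desilylation and oxidation. Oxidising before hydrogenating merges the two C8 epimers into one compound.

**18 ⇒ 17 (key disconnection).** The bonds C1–C9 and C10–C11 are cut together, which opens ring C and ring D and leads to the open-chain 1,10-enyne 17. No other pair of bonds removes both carbocycles in one step while leaving a precursor that hangs entirely on a stereodefined chroman. The forward reaction must be Markovnikov at the alkyne, must close a nine-membered ring, and must select one face of the C1=C11 alkene.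

**17 ⇒ 16 ⇒ 14 + 15.** The C8–C9 bond is cut to aldehyde 14 and ethynylmagnesium bromide 15. The carbinol is silylated so that it survives the gold catalyst.

**14 ⇒ 13 ⇒ 12 ⇒ 11 ⇒ 10 ⇒ 8.** The C1=C11 bond is cut by a Wittig disconnection to aldehyde 11, which comes from the allyl group of 8 by hydroboration and oxidation. The C6–C8 arm is carried as a silyl-protected propanol, so only one alkene is present when the borane is used and the two arms never compete.

**8 ⇒ 6 + 7, and 6 ⇒ 5.** Both carbon substituents of C4 are attached to the lactone carbonyl carbon of 5. C12 comes by single addition of a methyl carbanion (hemiketal 6), and C3 by allylation of the derived oxocarbenium ion with allyltrimethylsilane 7. The order is chosen so that the second nucleophile enters anti to the C5 arm.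

**5 ⇒ 3 + 4.** The C5–C6 bond is cut to the lactone enolate of 3 and iodide 4. The 4-phenyl group directs the alkylation trans.

**3 ⇒ 1 + 2.** The C1′–phenyl bond is cut to 5,7-dimethoxycoumarin 1 and phenylboronic acid 2. This catalytic asymmetric conjugate addition is the only step that introduces absolute configuration; every later stereocentre is relayed from C1′.

## Alternatives that were turned down

**Alternative 1: Ireland–Claisen ring contraction.**
- Disconnection: the C4–C5 bond of ring C. The nine-membered acid A1 (C4 bearing the 3,5-dimethoxyphenoxy group and a carboxyl, C5 a vinyl group, C8 a dioxolane, ring D in place) would arise from the thirteen-membered α-aryloxy allylic lactone A2.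
- Forward key step: [3,3] rearrangement of the silyl ketene acetal of A2.
- For: the medium ring is never closed directly, a thirteen-membered lactonisation is easy, C4 and C5 are set in one suprafacial event, and C1/C9 come from a preformed cyclobutane and are secure.
- Against: the relative configuration C4/C5 depends on the enolate geometry of an α-aryloxy ester and on a chair/boat choice inside a macrocycle, neither of which is predictable. After A1 the carboxyl must still be reduced to the C12 methyl, the vinyl group turned into the phenyl-bearing C1′, and C1′ joined to the arene with control of a late benzylic stereocentre. An enantiopure, doubly functionalised cyclobutane is also needed.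
- Comparison: it is stronger on the security of C1/C9 and on precedent for the ring-forming event. The chosen route sets C1′ first and catalytically, needs no chiral cyclobutane building block, and is shorter after the key step.

**Alternative 2: ring-closing metathesis at C2=C3.**
- Disconnection: the C2=C3 bond of the Z-cyclononene ketone A3, which would come from diene A4 (vinyl on C4 of the chroman, vinyl on C1 of a trans-cyclobutyl ketone).
- Forward key step: ring closure with a ruthenium carbene catalyst.
- For: the reaction type is well established, all five stereocentres are in place before the ring closes, and only a hydrogenation follows.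
- Against: both alkenes are hindered (one on the fully substituted ether carbon C4, one on a cyclobutane carbon next to the quaternary C11), and a nine-membered ring is among the least favourable for metathesis, so oligomerisation is the likely outcome. A4 also requires an enantiopure trans-cyclobutane fragment and a fragment coupling.
- Comparison: it is stronger in stereochemical predictability, because the ring closure creates no stereocentre. The chosen route forms the four- and the nine-membered ring together from a linear precursor that needs no second chiral fragment, at the price of a new substrate class.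

**Alternative 3: late enone–alkene photocycloaddition.**
- Disconnection: the bonds C9–C10 and C1–C11 of ring D only, from the chroman-fused Z-cyclononenone A6 and 2-methylpropene A7, giving ketone A5, which is the same compound as 22.
- Forward key step: sensitised irradiation of A6 with A7.
- For: head-to-tail regiochemistry of enone/1,1-disubstituted alkene photocycloadditions matches the target, the product lies directly on the chosen route, and C9 can be corrected by epimerisation.
- Against: the nine-membered enone must be made by a separate medium-ring closure, the excited Z-enone can relax by Z/E isomerisation, and the face of C1 in a flexible ring is not anchored. The step is intermolecular with a gaseous alkene.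
- Comparison: it is as strong or stronger in precedent for the cyclobutane-forming event. The chosen route solves ring C and ring D in one intramolecular step, and the chemistry of A6 is kept as the fallback for that step.

Key step: step 12

Assumption: the carbinol carbon C8 formed in step 10 is not controlled. Compounds 16, 17, 18 and 19 are each carried as the pair of C8 epimers (no descriptor at C8 in their structures), which converge when C8 is oxidised in step 14.

## Route

Step 1
Reactants: 1 5,7-dimethoxycoumarin; 2 phenylboronic acid
Product: 3 (R)-5,7-dimethoxy-4-phenylchroman-2-one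
Conditions: Rh(acac)(C2H4)2 (3 mol %), (R)-SEGPHOS (3.3 mol %), excess 2, dioxane/H2O 10:1, 60 °C
Reagents that add atoms: phenylboronic acid (2), OB(O)c1ccccc1
Why: Hayashi–Miyaura conjugate addition: an aryl complex of monovalent rhodium inserts the coumarin C3=C4 bond and the oxa-π-allyl species is protonated by water. The (R)-bisphosphine selects the coumarin face that gives the 4R lactone, the sense known for 4-arylchroman-2-ones, and sets C1′.

Step 2
Reactants: 3 (R)-5,7-dimethoxy-4-phenylchroman-2-one; 4 tert-butyl(3-iodopropoxy)dimethylsilane
Product: 5 (3S,4R)-3-[3-(tert-butyldimethylsilyloxy)propyl]-5,7-dimethoxy-4-phenylchroman-2-one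
Conditions: LiN(SiMe3)2, THF, −78 °C; then 4, DMPU, −78 → −40 °C
Reagents that add atoms: tert-butyl(3-iodopropoxy)dimethylsilane (4), CC(C)(C)[Si](C)(C)OCCCI
Why: Lactone enolate alkylation with a primary iodide. The electrophile approaches C3 anti to the pseudoaxial 4-phenyl group, which gives the 3,4-trans lactone and sets C5; the enolate is kept cold so that the aryl ester does not open to a ketene.

Step 3
Reactants: 5 (3S,4R)-3-[3-(tert-butyldimethylsilyloxy)propyl]-5,7-dimethoxy-4-phenylchroman-2-one
Product: 6 (3S,4R)-3-[3-(tert-butyldimethylsilyloxy)propyl]-5,7-dimethoxy-2-methyl-4-phenylchroman-2-ol (both anomers; in equilibrium with the open hydroxy ketone)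
Conditions: MeLi (1.1 equiv), THF, −78 °C; NH4Cl aq at −78 °C
Reagents that add atoms: methyllithium, [Li]C
Why: Single addition of an organolithium to a lactone. At −78 °C the lithium hemiketal alkoxide should persist and is quenched cold, which installs C12 and avoids a second addition.

Step 4
Reactants: 6 (3S,4R)-3-[3-(tert-butyldimethylsilyloxy)propyl]-5,7-dimethoxy-2-methyl-4-phenylchroman-2-ol; 7 allyltrimethylsilane
Product: 8 (2R,3S,4R)-2-allyl-3-[3-(tert-butyldimethylsilyloxy)propyl]-5,7-dimethoxy-2-methyl-4-phenylchromane
Conditions: BF3·OEt2, CH2Cl2, −78 → −40 °C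
Reagents that add atoms: allyltrimethylsilane (7), C=CC[Si](C)(C)C
Why: Hosomi–Sakurai allylation of a ketal-derived cyclic oxocarbenium ion. The cation should prefer the half-chair in which the 4-phenyl group (peri to the 5-methoxy group) and the 3-alkyl arm (allylic strain with the 2-methyl group) are pseudoaxial, and the silane attacks axially, anti to the neighbouring C5 arm. The allyl group then ends trans to that arm and the methyl group cis to it, which is the C4 configuration of the target.

Step 5
Reactants: 8 (2R,3S,4R)-2-allyl-3-[3-(tert-butyldimethylsilyloxy)propyl]-5,7-dimethoxy-2-methyl-4-phenylchromane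
Product: 10 3-[(2R,3S,4R)-3-[3-(tert-butyldimethylsilyloxy)propyl]-5,7-dimethoxy-2-methyl-4-phenylchroman-2-yl]propan-1-ol, via B-alkyl-9-borabicyclo[3.3.1]nonane 9 (not isolated)
Conditions: 9-BBN, THF, 0 °C → rt; then NaOH aq, H2O2, 0 °C → rt
Reagents that add atoms: 9-borabicyclo[3.3.1]nonane, B1C2CCCC1CCC2 (boron bicycle of 9 only); hydrogen peroxide, OO
Why: Brown hydroboration–oxidation. The borane places boron on the terminal carbon of the only alkene present and the C–B bond is oxidised with retention.

Step 6
Reactants: 10 3-[(2R,3S,4R)-3-[3-(tert-butyldimethylsilyloxy)propyl]-5,7-dimethoxy-2-methyl-4-phenylchroman-2-yl]propan-1-ol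
Product: 11 3-[(2R,3S,4R)-3-[3-(tert-butyldimethylsilyloxy)propyl]-5,7-dimethoxy-2-methyl-4-phenylchroman-2-yl]propanal
Conditions: Dess–Martin periodinane, NaHCO3, CH2Cl2, 0 °C → rt
Reagents that add atoms: none
Why: Dess–Martin oxidation of a primary alcohol to the aldehyde under buffered conditions; the silyl ether and the electron-rich arene are not touched.

Step 7
Reactants: 11 3-[(2R,3S,4R)-3-[3-(tert-butyldimethylsilyloxy)propyl]-5,7-dimethoxy-2-methyl-4-phenylchroman-2-yl]propanal
Product: 12 (2R,3S,4R)-3-[3-(tert-butyldimethylsilyloxy)propyl]-5,7-dimethoxy-2-methyl-2-(4-methylpent-3-enyl)-4-phenylchromane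
Conditions: i-PrPPh3I, n-BuLi, THF, 0 °C; then 11, −78 °C → rt
Reagents that add atoms: isopropyltriphenylphosphonium iodide, CC(C)[P+](c1ccccc1)(c1ccccc1)c1ccccc1.[I-]
Why: Wittig olefination with the non-stabilised isopropylidene ylide turns the aldehyde carbon (C1) into the trisubstituted C1=C11 alkene, which has no E/Z issue.

Step 8
Reactants: 12 (2R,3S,4R)-3-[3-(tert-butyldimethylsilyloxy)propyl]-5,7-dimethoxy-2-methyl-2-(4-methylpent-3-enyl)-4-phenylchromane
Product: 13 3-[(2R,3S,4R)-5,7-dimethoxy-2-methyl-2-(4-methylpent-3-enyl)-4-phenylchroman-3-yl]propan-1-ol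
Conditions: n-Bu4NF, THF, rt
Reagents that add atoms: none
Why: Fluoride cleavage of the primary silyl ether; nothing else in the molecule is fluoride-labile.

Step 9
Reactants: 13 3-[(2R,3S,4R)-5,7-dimethoxy-2-methyl-2-(4-methylpent-3-enyl)-4-phenylchroman-3-yl]propan-1-ol
Product: 14 3-[(2R,3S,4R)-5,7-dimethoxy-2-methyl-2-(4-methylpent-3-enyl)-4-phenylchroman-3-yl]propanal
Conditions: Dess–Martin periodinane, NaHCO3, CH2Cl2, 0 °C → rt
Reagents that add atoms: none
Why: Dess–Martin oxidation to the C8 aldehyde; the trisubstituted alkene is inert.

Step 10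
Reactants: 14 3-[(2R,3S,4R)-5,7-dimethoxy-2-methyl-2-(4-methylpent-3-enyl)-4-phenylchroman-3-yl]propanal; 15 ethynylmagnesium bromide
Product: 16 5-[(2R,3S,4R)-5,7-dimethoxy-2-methyl-2-(4-methylpent-3-enyl)-4-phenylchroman-3-yl]pent-1-yn-3-ol (both carbinol epimers)
Conditions: HC≡CMgBr, THF, −78 → 0 °C; NH4Cl aq
Reagents that add atoms: ethynylmagnesium bromide (15), C#C[Mg]Br
Why: Grignard addition of the acetylide to an unhindered aldehyde forms C8–C9. The stereocentres are too remote to bias C8, so both epimers form and are carried on.

Step 11
Reactants: 16 5-[(2R,3S,4R)-5,7-dimethoxy-2-methyl-2-(4-methylpent-3-enyl)-4-phenylchroman-3-yl]pent-1-yn-3-ol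
Product: 17 tert-butyldimethylsilyl ether of 16: (2R,3S,4R)-3-[3-(tert-butyldimethylsilyloxy)pent-4-ynyl]-5,7-dimethoxy-2-methyl-2-(4-methylpent-3-enyl)-4-phenylchromane (both C8 epimers)
Conditions: t-BuMe2SiCl, imidazole, DMF, rt
Reagents that add atoms: tert-butyldimethylsilyl chloride, CC(C)(C)[Si](C)(C)Cl
Why: Imidazole-mediated silylation of the secondary propargylic alcohol. The bulky silyl ether blocks Meyer–Schuster chemistry and oxygen coordination to gold in the next step.

Step 12
Reactants: 17 (2R,3S,4R)-3-[3-(tert-butyldimethylsilyloxy)pent-4-ynyl]-5,7-dimethoxy-2-methyl-2-(4-methylpent-3-enyl)-4-phenylchromane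
Product: 18 cyclobutene-fused tricycle: the 5,7-dimethoxy-4-phenylchroman trans-fused at C4–C5 to the nine-membered ring C1–C9, which carries the C1/C9=C10/C11 cyclobutene with gem-dimethyl C11 and the silyl ether at C8 (1S,4R,5S,1′R; both C8 epimers)
Conditions: [Au(NCMe){P(t-Bu)2(biphenyl-2-yl)}]SbF6 (5 mol %), CH2Cl2, 2 mM, slow addition of 17, 23 °C
Reagents that add atoms: none
Why: Proposed new method: cationic monovalent gold binds the terminal alkyne of 17 and slips toward C10, the nucleophilic alkene carbon C1 attacks the internal carbon C9 anti to gold (cyclopropyl gold carbene/homoallyl cation continuum), and the alkenylgold carbon C10 then closes on the tertiary C11 cation and releases the catalyst, a stepwise formal [2+2]; the closest known reaction type is the gold-catalysed [2+2] macrocyclisation of 1,n-enynes with an aryl alkyne and a trisubstituted alkene, and what is new is an alkyl alkyne carrying a propargylic silyl ether. Ring C closes in 9-exo-dig mode (C9≡C10 stays outside the ring), and ring D closes by attack of the C9=C10 alkenylgold on C11 with the double bond inside the new four-membered ring. Markovnikov attack at C9 is required; the terminal alkyne secures it, because gold can sit on the unsubstituted C10 while charge builds on the substituted carbon, and attack at C10 would need a ten-membered ring. The silyloxy group withdraws only inductively, and propargylic silyl ethers are tolerated with the same regiochemistry in gold-catalysed cyclisations of shorter enynes. The gem-dimethyl terminus fixes the polarity of the alkene, so that C1 and not C11 bonds to C9. The new stereocentre C1 is controlled by the chroman: with the phenyl group and both arms equatorial the torsion C3–C4–C5–C6 is gauche with a fixed sign, and ring C can reach its low-strain twist-boat-chair (C4 and C1 at corners) only if the torsion C8–C9–C1–C2 has the same sign, which puts H-1 on the side of H-5 as in the target. High dilution with slow addition suppresses oligomers, and the bulky phosphine disfavours digold acetylide resting states.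

Step 13
Reactants: 18 cyclobutene-fused tricycle with the silyl ether at C8
Product: 19 cyclobutenyl carbinol: 18 with free OH at C8 (1S,4R,5S,1′R; both C8 epimers)
Conditions: n-Bu4NF, THF, rt → 40 °C
Reagents that add atoms: none
Why: Fluoride desilylation of the secondary allylic silyl ether.

Step 14
Reactants: 19 cyclobutenyl carbinol
Product: 20 enone: C8 ketone conjugated with the C9=C10 cyclobutene (1S,4R,5S,1′R)
Conditions: Dess–Martin periodinane, NaHCO3, CH2Cl2, 0 °C → rt
Reagents that add atoms: none
Why: Dess–Martin oxidation of the allylic alcohol removes the C8 stereocentre, so both epimers converge on one enone.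

Step 15
Reactants: 20 enone
Product: 21 cis-fused ketone: C8 ketone with saturated ring D and H-9 cis to H-1 (1R,4R,5S,9R,1′R)
Conditions: H2 (1 atm), Pd/C, EtOAc, rt
Reagents that add atoms: none
Why: Heterogeneous hydrogenation of the strained, conjugated cyclobutene. Hydrogen should be delivered to the open face that carries H-1 (ring C covers the other), so the cis-fused ketone is expected; ketone, arene and the diarylmethine are inert under these conditions.

Step 16
Reactants: 21 cis-fused ketone
Product: 22 trans-fused ketone (1R,4R,5S,9S,1′R)
Conditions: NaOMe, MeOH/THF, rt → 40 °C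
Reagents that add atoms: none
Why: Base-mediated epimerisation through the C8 enolate. C9 is the only enolisable stereocentre, and the trans 4/9 ring junction is the thermodynamically preferred one for ketones of the caryophyllane type, which sets C9.

Step 17
Reactants: 22 trans-fused ketone
Product: 23 diphenol ketone: 22 with both O-methyl groups removed (1R,4R,5S,9S,1′R)
Conditions: BBr3, CH2Cl2, −78 → 0 °C; NaHCO3 aq
Reagents that add atoms: none
Why: Lewis-acid cleavage of both aryl methyl ethers (bromide attacks the methyl groups of the boron-complexed ethers). It is placed here because no alkene is present; the ring ether, with a fully substituted alkyl carbon and a hindered oxygen, should persist.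

Step 18
Reactants: 23 diphenol ketone
Product: 24 diphenol with the C8 exocyclic methylene (1R,4R,5S,9S,1′R)
Conditions: Ph3PCH3Br, KOt-Bu (6 equiv each), THF/toluene, 0 → 60 °C; NH4Cl aq
Reagents that add atoms: methyltriphenylphosphonium bromide, C[P+](c1ccccc1)(c1ccccc1)c1ccccc1.[Br-]
Why: Wittig methylenation with excess salt-free ylide. The phenols are carried as phenoxides, and the thermodynamic trans configuration at C9 is kept under the basic conditions.

Step 19
Reactants: 24 diphenol with the C8 exocyclic methylene
Product: 26 target CNP0253700.4 (1R,4R,5S,9S,1′R), via bis-iminium dichloride 25 (not isolated)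
Conditions: POCl3, DMF, EtOAc, 0 °C → rt; then H2O, NaOAc, rt
Reagents that add atoms: N,N-dimethylformamide, CN(C)C=O; phosphoryl chloride, O=P(Cl)(Cl)Cl (chloride of 25 only); water, O
Why: Vilsmeier–Haack formylation. The chloroiminium ion attacks the two free positions of ring A, each activated by three oxygen substituents, and the bis-iminium salt is hydrolysed on work-up; at this temperature the arene should be far more nucleophilic than the 1,1-disubstituted alkene.

## Compound list

1 | 5,7-dimethoxycoumarin | COc1cc(OC)c2ccc(=O)oc2c1 | starting material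
2 | phenylboronic acid | OB(O)c1ccccc1 | starting material
3 | (R)-5,7-dimethoxy-4-phenylchroman-2-one | O=C1C[C@H](c2ccccc2)c2c(OC)cc(OC)cc2O1 | intermediate
4 | tert-butyl(3-iodopropoxy)dimethylsilane | CC(C)(C)[Si](C)(C)OCCCI | starting material
5 | (3S,4R)-3-[3-(tert-butyldimethylsilyloxy)propyl]-5,7-dimethoxy-4-phenylchroman-2-one | CC(C)(C)[Si](C)(C)OCCC[C@H]1[C@H](c2ccccc2)c2c(OC)cc(OC)cc2OC1=O | intermediate
6 | (3S,4R)-3-[3-(tert-butyldimethylsilyloxy)propyl]-5,7-dimethoxy-2-methyl-4-phenylchroman-2-ol, both anomers | CC(C)(C)[Si](C)(C)OCCC[C@H]1[C@H](c2ccccc2)c2c(OC)cc(OC)cc2OC1(C)O | intermediate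
7 | allyltrimethylsilane | C=CC[Si](C)(C)C | starting material
8 | (2R,3S,4R)-2-allyl-3-[3-(tert-butyldimethylsilyloxy)propyl]-5,7-dimethoxy-2-methyl-4-phenylchromane | CC(C)(C)[Si](C)(C)OCCC[C@H]1[C@H](c2ccccc2)c2c(OC)cc(OC)cc2O[C@]1(C)CC=C | intermediate
9 | B-alkyl-9-borabicyclo[3.3.1]nonane from 8 | CC(C)(C)[Si](C)(C)OCCC[C@H]1[C@H](c2ccccc2)c2c(OC)cc(OC)cc2O[C@]1(C)CCCB1C2CCCC1CCC2 | intermediate (not isolated)
10 | 3-[(2R,3S,4R)-3-[3-(tert-butyldimethylsilyloxy)propyl]-5,7-dimethoxy-2-methyl-4-phenylchroman-2-yl]propan-1-ol | CC(C)(C)[Si](C)(C)OCCC[C@H]1[C@H](c2ccccc2)c2c(OC)cc(OC)cc2O[C@]1(C)CCCO | intermediate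
11 | 3-[(2R,3S,4R)-3-[3-(tert-butyldimethylsilyloxy)propyl]-5,7-dimethoxy-2-methyl-4-phenylchroman-2-yl]propanal | CC(C)(C)[Si](C)(C)OCCC[C@H]1[C@H](c2ccccc2)c2c(OC)cc(OC)cc2O[C@]1(C)CCC=O | intermediate
12 | (2R,3S,4R)-3-[3-(tert-butyldimethylsilyloxy)propyl]-5,7-dimethoxy-2-methyl-2-(4-methylpent-3-enyl)-4-phenylchromane | CC(C)(C)[Si](C)(C)OCCC[C@H]1[C@H](c2ccccc2)c2c(OC)cc(OC)cc2O[C@]1(C)CCC=C(C)C | intermediate
13 | 3-[(2R,3S,4R)-5,7-dimethoxy-2-methyl-2-(4-methylpent-3-enyl)-4-phenylchroman-3-yl]propan-1-ol | OCCC[C@H]1[C@H](c2ccccc2)c2c(OC)cc(OC)cc2O[C@]1(C)CCC=C(C)C | intermediate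
14 | 3-[(2R,3S,4R)-5,7-dimethoxy-2-methyl-2-(4-methylpent-3-enyl)-4-phenylchroman-3-yl]propanal | O=CCC[C@H]1[C@H](c2ccccc2)c2c(OC)cc(OC)cc2O[C@]1(C)CCC=C(C)C | intermediate
15 | ethynylmagnesium bromide | C#C[Mg]Br | starting material
16 | 5-[(2R,3S,4R)-5,7-dimethoxy-2-methyl-2-(4-methylpent-3-enyl)-4-phenylchroman-3-yl]pent-1-yn-3-ol, both C8 epimers | C#CC(O)CC[C@H]1[C@H](c2ccccc2)c2c(OC)cc(OC)cc2O[C@]1(C)CCC=C(C)C | intermediate
17 | tert-butyldimethylsilyl ether of 16 (1,10-enyne, both C8 epimers) | C#CC(O[Si](C)(C)C(C)(C)C)CC[C@H]1[C@H](c2ccccc2)c2c(OC)cc(OC)cc2O[C@]1(C)CCC=C(C)C | intermediate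
18 | cyclobutene-fused tricycle with C8 silyl ether (1S,4R,5S,1′R; both C8 epimers) | CC(C)(C)[Si](C)(C)OC1CC[C@H]2[C@H](c3ccccc3)c3c(OC)cc(OC)cc3O[C@]2(C)CC[C@@H]2C1=CC2(C)C | intermediate
19 | cyclobutenyl carbinol (1S,4R,5S,1′R; both C8 epimers) | OC1CC[C@H]2[C@H](c3ccccc3)c3c(OC)cc(OC)cc3O[C@]2(C)CC[C@@H]2C1=CC2(C)C | intermediate
20 | enone, C8 ketone with C9=C10 (1S,4R,5S,1′R) | O=C1CC[C@H]2[C@H](c3ccccc3)c3c(OC)cc(OC)cc3O[C@]2(C)CC[C@@H]2C1=CC2(C)C | intermediate
21 | cis-fused ketone (1R,4R,5S,9R,1′R) | O=C1CC[C@H]2[C@H](c3ccccc3)c3c(OC)cc(OC)cc3O[C@]2(C)CC[C@@H]2[C@H]1CC2(C)C | intermediate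
22 | trans-fused ketone (1R,4R,5S,9S,1′R) | O=C1CC[C@H]2[C@H](c3ccccc3)c3c(OC)cc(OC)cc3O[C@]2(C)CC[C@@H]2[C@@H]1CC2(C)C | intermediate
23 | diphenol ketone (1R,4R,5S,9S,1′R) | O=C1CC[C@H]2[C@H](c3ccccc3)c3c(O)cc(O)cc3O[C@]2(C)CC[C@@H]2[C@@H]1CC2(C)C | intermediate
24 | diphenol with C8 exocyclic methylene (1R,4R,5S,9S,1′R) | C=C1CC[C@H]2[C@H](c3ccccc3)c3c(O)cc(O)cc3O[C@]2(C)CC[C@@H]2[C@@H]1CC2(C)C | intermediate
25 | bis(dimethyliminium) dichloride of the target | C=C1CC[C@H]2[C@H](c3ccccc3)c3c(O)c(C=[N+](C)C)c(O)c(C=[N+](C)C)c3O[C@]2(C)CC[C@@H]2[C@@H]1CC2(C)C.[Cl-].[Cl-] | intermediate (not isolated)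
26 | CNP0253700.4 (1R,4R,5S,9S,1′R) | C=C1CC[C@H]2[C@H](c3ccccc3)c3c(O)c(C=O)c(O)c(C=O)c3O[C@]2(C)CC[C@@H]2[C@@H]1CC2(C)C | target

## Step count and least certain steps

Total: 19 steps. Longest linear sequence: 19 steps (1 → 26); the route is fully linear, and 2, 4, 7 and 15 are bought.

**Step 12 (key step).** The propargylic silyloxy group may slow or misdirect the attack on the alkyne, the terminal alkyne may tie up the catalyst as a digold acetylide, the C11 cation may lose a proton before ring D closes, or the facial selection at C1 may be insufficient. The fallback uses known reaction types, sets out from aldehyde 14 and returns at ketone 21. Vinylmagnesium bromide adds to 14 to give the allylic alcohol F1. Dess–Martin oxidation gives the vinyl ketone F2. Ring-closing metathesis with the second-generation Grubbs catalyst RuCl2(PCy3)(H2IMes)(=CHPh) in dilute toluene at 80 °C joins C1 and C9 with loss of 2-methylpropene and gives the Z-cyclononenone F3. Irradiation of F3 with excess 2-methylpropene (365 nm, CH2Cl2, −78 °C) should give the head-to-tail cyclobutane as 21 together with 22, and step 16 converges both on 22. The face of C1 is then decided in the photocycloaddition, not by gold.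

**Step 4.** The pseudoaxial 4-phenyl group sits 1,3 to the incoming allylsilane and may override the anti-to-arm preference, so facial selectivity at C4 may be poor or reversed. Proton loss from the oxocarbenium ion to the enol ether is a second risk. The fallback applies when the nucleophile enters mainly cis to the C5 arm. It reverses the order in which the two C4 substituents arrive, sets out from lactone 5 and returns at 12. (4-Methylpent-3-enyl)magnesium bromide at −78 °C gives the hemiketal F4. AlMe3 in CH2Cl2 (−78 → 0 °C) then delivers the methyl group to the oxocarbenium ion with the same facial preference, which now gives the required configuration, and steps 3 to 7 are bypassed.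

**Step 3.** The tetrahedral intermediate may collapse to the phenoxide ketone, which takes up a second equivalent, or the lactone may be enolised. The fallback sets out from 5 and returns at 6. Ring opening with Me(MeO)NH·HCl and i-PrMgCl gives the Weinreb amide F5, and excess methylmagnesium bromide stops at the methyl ketone, which closes to hemiketal 6 on work-up.

**Step 1.** The peri 5-methoxy group may retard insertion at C4 so that protodeboronation of 2 wins. The fallback sets out from 1 and 2 and returns at 3. An oxidative Heck arylation (Pd(OAc)2, 1,10-phenanthroline, O2, DMF) gives 5,7-dimethoxy-4-phenylcoumarin F6. A copper hydride conjugate reduction (Cu(OAc)2, DTBM-SEGPHOS in the enantiomer that gives the R lactone, (EtO)2MeSiH, t-BuOH, toluene) then sets C1′.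

**Step 19.** The chloroiminium ion or the hydrogen chloride formed may attack the exocyclic alkene, or the second formylation may stall on the deactivated ring. The fallback formylates before the alkene exists, sets out from 23 and returns at 26. Rieche formylation (Cl2CHOMe, TiCl4, CH2Cl2, −78 → 0 °C) of 23 gives the diformyl diphenol ketone F7. Condensation with butan-1-amine masks both aldehydes as the bis-aldimine F8. Wittig methylenation of the ketone gives the bis-aldimine alkene F9, and dilute aqueous acetic acid releases 26.

## Further compounds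

F1 | step 12 | 5-[(2R,3S,4R)-5,7-dimethoxy-2-methyl-2-(4-methylpent-3-enyl)-4-phenylchroman-3-yl]pent-1-en-3-ol, both carbinol epimers | C=CC(O)CC[C@H]1[C@H](c2ccccc2)c2c(OC)cc(OC)cc2O[C@]1(C)CCC=C(C)C
F2 | step 12 | 5-[(2R,3S,4R)-5,7-dimethoxy-2-methyl-2-(4-methylpent-3-enyl)-4-phenylchroman-3-yl]pent-1-en-3-one | C=CC(=O)CC[C@H]1[C@H](c2ccccc2)c2c(OC)cc(OC)cc2O[C@]1(C)CCC=C(C)C
F3 | step 12 | chroman-fused Z-cyclononenone, C8 ketone with C1=C9 | O=C1CC[C@H]2[C@H](c3ccccc3)c3c(OC)cc(OC)cc3O[C@]2(C)CC/C=C\1
F4 | step 4 | (3S,4R)-3-[3-(tert-butyldimethylsilyloxy)propyl]-5,7-dimethoxy-2-(4-methylpent-3-enyl)-4-phenylchroman-2-ol, both anomers | CC(C)(C)[Si](C)(C)OCCC[C@H]1[C@H](c2ccccc2)c2c(OC)cc(OC)cc2OC1(O)CCC=C(C)C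
F5 | step 3 | (2S)-5-(tert-butyldimethylsilyloxy)-2-[(R)-(2-hydroxy-4,6-dimethoxyphenyl)(phenyl)methyl]-N-methoxy-N-methylpentanamide | CON(C)C(=O)[C@@H](CCCO[Si](C)(C)C(C)(C)C)[C@H](c1ccccc1)c1c(O)cc(OC)cc1OC
F6 | step 1 | 5,7-dimethoxy-4-phenylcoumarin | COc1cc(OC)c2c(-c3ccccc3)cc(=O)oc2c1
F7 | step 19 | diformyl diphenol ketone (1R,4R,5S,9S,1′R) | O=C1CC[C@H]2[C@H](c3ccccc3)c3c(O)c(C=O)c(O)c(C=O)c3O[C@]2(C)CC[C@@H]2[C@@H]1CC2(C)C
F8 | step 19 | bis(N-butylaldimine) of F7 | O=C1CC[C@H]2[C@H](c3ccccc3)c3c(O)c(C=NCCCC)c(O)c(C=NCCCC)c3O[C@]2(C)CC[C@@H]2[C@@H]1CC2(C)C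
F9 | step 19 | bis(N-butylaldimine) of the target | C=C1CC[C@H]2[C@H](c3ccccc3)c3c(O)c(C=NCCCC)c(O)c(C=NCCCC)c3O[C@]2(C)CC[C@@H]2[C@@H]1CC2(C)C
A1 | alternative 1 | nine-membered carbocyclic acid with C4 aryloxy and carboxyl, C5 vinyl, C8 dioxolane | C12(OCCO1)CC[C@@H](C=C)[C@@](Oc1cc(OC)cc(OC)c1)(C(=O)O)CC[C@@H]1[C@@H]2CC1(C)C
A2 | alternative 1 | thirteen-membered α-(3,5-dimethoxyphenoxy) allylic lactone with the trans-cyclobutane and the C8 dioxolane (alkene geometry and C4 left open) | O=C1OCC=CCCC2(OCCO2)[C@H]2CC(C)(C)[C@@H]2CCC1Oc1cc(OC)cc(OC)c1
A3 | alternative 2 | Z-cyclononene with C2=C3 and C8 ketone | O=C1CC[C@H]2[C@H](c3ccccc3)c3c(OC)cc(OC)cc3O[C@]2(C)/C=C\[C@@H]2[C@@H]1CC2(C)C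
A4 | alternative 2 | diene: 2-vinylchroman bearing the trans-2-vinyl-3,3-dimethylcyclobutyl ketone | O=C(CC[C@H]1[C@H](c2ccccc2)c2c(OC)cc(OC)cc2O[C@]1(C)C=C)[C@H]1CC(C)(C)[C@@H]1C=C
A5 | alternative 3 | trans-fused C8 ketone, identical with 22 | O=C1CC[C@H]2[C@H](c3ccccc3)c3c(OC)cc(OC)cc3O[C@]2(C)CC[C@@H]2[C@@H]1CC2(C)C
A6 | alternative 3 | chroman-fused Z-cyclononenone, C8 ketone with C1=C9 | O=C1CC[C@H]2[C@H](c3ccccc3)c3c(OC)cc(OC)cc3O[C@]2(C)CC/C=C\1
A7 | alternative 3 | 2-methylpropene | CC(C)=C
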